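The route rests on cutting ring B (C5–C10) across C5–C6 and C9–C10 into 2-silyloxybutadiene and an acyclic (E)-2-methyl-3-isopropenyl enal. One catalytic asymmetric Diels–Alder reaction closes ring B, sets the vicinal centres C5 (isopropenyl) and quaternary C10 (methyl plus a formyl group that becomes the C1–C3 arm) and leaves a C7 silyl enol ether. The structural feature exploited is the trans relation between the C10 arm and the C5 isopropenyl group, which is the (E)-geometry of the dienal transferred by suprafacial addition. The precursors are a trisubstituted dienal and an electron-rich diene; ring C is annulated later onto C8–C9.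

Key step: step 3

Remark: atoms are numbered as in an abietane (ring B = C5–C10; ring C = C8, C9, C11–C14; arm = C1–C3); the (S)-configured catalyst is chosen from the accepted pre-transition-state model for 2-substituted enals (its mirror image would give the antipode), and methyl 2-acetyl-3-methylbutanoate is taken as a catalogue chemical.

Step 1
Reactants: 1 methyl vinyl ketone
Product: 2 2-(triisopropylsilyloxy)buta-1,3-diene
Conditions: iPr3SiOTf (1.05 equiv), NEt3 (1.3 equiv), Et2O, 0 → 25 °C
Reagents that add atoms: triisopropylsilyl trifluoromethanesulfonate, CC(C)[Si](C(C)C)(C(C)C)OS(=O)(=O)C(F)(F)F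
Why: Soft enolisation in which the silyl triflate activates the carbonyl oxygen and the amine removes a methyl proton, giving the cross-conjugated 2-silyloxydiene (silyl enol ether formation).

Step 2
Reactants: 3 methacrolein; 4 2-(triphenylphosphoranylidene)propanal
Product: 5 (E)-2,4-dimethylpenta-2,4-dienal
Conditions: methacrolein in threefold excess, toluene, BHT (cat.), 80 °C, sealed vessel; distillation
Reagents that add atoms: none
Why: Wittig olefination with a formyl-stabilised ylide, which should give the (E)-trisubstituted enal under thermodynamic control, while the excess of volatile methacrolein suppresses a second olefination of the product.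

Step 3
Reactants: 2 2-(triisopropylsilyloxy)buta-1,3-diene; 5 (E)-2,4-dimethylpenta-2,4-dienal
Product: 6 (1R,6S)-1-methyl-6-(prop-1-en-2-yl)-4-(triisopropylsilyloxy)cyclohex-3-ene-1-carbaldehyde
Conditions: two equivalents of the diene, (S)-1-(2-methylphenyl)-3,3-diphenyltetrahydro-1H,3H-pyrrolo[1,2-c][1,3,2]oxazaborole (20 mol%), HNTf2 (18 mol%), CH2Cl2, −78 → −40 °C; NEt3 quench
Reagents that add atoms: none
Why: The protonated oxazaborolidine binds the formyl oxygen of 5 and lowers the LUMO of the conjugated C=C, and the diene adds in a concerted, asynchronous [4+2] cycloaddition in which its CH2 terminus next to the silyloxy carbon (future C6) bonds to the β-carbon (C5) and the other terminus (C9) to the α-carbon (C10). The closest known reaction type is the oxazaborolidinium-catalysed enantioselective Diels–Alder reaction of 2-substituted enals with 2-silyloxydienes. Ring B is closed by intermolecular cycloaddition with both σ-bonds formed suprafacially on each partner, so no ring-closure constraint arises. The relative configuration of C5 and C10 follows from the (E)-geometry of 5 (formyl trans to isopropenyl becomes arm trans to isopropenyl), and the absolute configuration follows from the catalyst, whose neighbouring phenyl group covers one face of the s-trans enal held by a formyl C–H···O contact, so that the diene reaches the open face. The step needs para regiochemistry, secured by the matched polarisation of the silyloxydiene and the complexed enal; reaction at the α,β- and not the γ,δ-alkene, secured because only the former is conjugated directly to the bound formyl group; and enantioface selection, secured by the catalyst.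

Step 4
Reactants: 6 (1R,6S)-1-methyl-6-(prop-1-en-2-yl)-4-(triisopropylsilyloxy)cyclohex-3-ene-1-carbaldehyde; 7 trimethyl phosphonoacetate
Product: 8 methyl (E)-3-[(1S,6S)-1-methyl-6-(prop-1-en-2-yl)-4-(triisopropylsilyloxy)cyclohex-3-en-1-yl]prop-2-enoate
Conditions: NaH, THF, 0 → 40 °C
Reagents that add atoms: none
Why: Horner–Wadsworth–Emmons olefination of a non-enolisable neopentyl aldehyde, which should give the (E)-enoate and leaves the silyl enol ether and both stereocentres untouched.

Step 5
Reactants: 8 methyl (E)-3-[(1S,6S)-1-methyl-6-(prop-1-en-2-yl)-4-(triisopropylsilyloxy)cyclohex-3-en-1-yl]prop-2-enoate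
Product: 9 methyl 3-[(1R,6S)-1-methyl-6-(prop-1-en-2-yl)-4-(triisopropylsilyloxy)cyclohex-3-en-1-yl]propanoate
Conditions: Cu(OAc)2·H2O (5 mol%), 1,2-bis(diphenylphosphino)benzene (5 mol%), (EtO)2MeSiH (2 equiv), t-BuOH (2 equiv), toluene, 25 °C
Reagents that add atoms: none
Why: Copper hydride-catalysed conjugate reduction delivers hydride only to the polarised enoate C=C, so the isopropenyl group and the silyl enol ether should not be reduced.

Step 6
Reactants: 9 methyl 3-[(1R,6S)-1-methyl-6-(prop-1-en-2-yl)-4-(triisopropylsilyloxy)cyclohex-3-en-1-yl]propanoate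
Product: 10 methyl 3-[(1R,6S)-1-methyl-4-oxo-6-(prop-1-en-2-yl)cyclohex-2-en-1-yl]propanoate
Conditions: Pd(OAc)2 (1.1 equiv), DMSO, 45 °C
Reagents that add atoms: none
Why: Saegusa–Ito oxidation, in which the regiodefined enol ether is palladated at C8 and β-hydride elimination can only take a C9 hydrogen, so the C8=C9 enone should form without involving C6 or the stereocentres.

Step 7
Reactants: 11 methyl 2-acetyl-3-methylbutanoate
Product: 13 methyl 4-bromo-3-oxo-2-(propan-2-yl)butanoate, via 2-bromo keto ester 12 (not isolated)
Conditions: Br2 (1.0 equiv), CHCl3, 0 → 25 °C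
Reagents that add atoms: bromine, BrBr
Why: Bromination of a 2-alkylacetoacetate, in which the first-formed tertiary 2-bromo ester is isomerised by the liberated HBr to the more stable 4-bromo ketone (α-halogenation of a ketone).

Step 8
Reactants: 13 methyl 4-bromo-3-oxo-2-(propan-2-yl)butanoate
Product: 14 methyl 3-oxo-4-(phenylsulfonyl)-2-(propan-2-yl)butanoate
Conditions: PhSO2Na (1.2 equiv), DMF, 25 °C
Reagents that add atoms: sodium benzenesulfinate, [Na+].[O-]S(=O)c1ccccc1
Why: SN2 displacement of the α-bromo ketone by the soft sulfur atom of the sulfinate gives the β-keto sulfone (sulfinate S-alkylation).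

Step 9
Reactants: 14 methyl 3-oxo-4-(phenylsulfonyl)-2-(propan-2-yl)butanoate
Product: 15 methyl 3-(methoxymethoxy)-4-(phenylsulfonyl)-2-(propan-2-yl)but-3-enoate (mixture of double-bond isomers)
Conditions: MeOCH2Cl (1.5 equiv), iPr2NEt (2 equiv), CH2Cl2, 0 → 25 °C
Reagents that add atoms: chloromethyl methyl ether, COCCl
Why: O-Alkylation of the β-keto sulfone enolate by the hard chloromethyl ether gives the enol acetal, every double-bond isomer of which is deprotonated to the same delocalised sulfonyl allyl anion.

Step 10
Reactants: 10 methyl 3-[(1R,6S)-1-methyl-4-oxo-6-(prop-1-en-2-yl)cyclohex-2-en-1-yl]propanoate; 15 methyl 3-(methoxymethoxy)-4-(phenylsulfonyl)-2-(propan-2-yl)but-3-enoate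
Product: 18 methyl 3-[(1S,2S)-5-hydroxy-7-(methoxymethoxy)-1-methyl-4-oxo-6-(propan-2-yl)-2-(prop-1-en-2-yl)-1,2,3,4-tetrahydronaphthalen-1-yl]propanoate, via Michael adduct 16 (not isolated), via cyclised sulfonyl diketone 17 (not isolated)
Conditions: LiOtBu (3.5 equiv), THF, −60 °C (sulfone 15 in excess first, then enone 10), → 25 °C, then 50 °C; aq. NH4Cl
Reagents that add atoms: none
Why: Hauser-type anionic annulation in which the sulfonyl-stabilised allyl anion of 15 adds through its sulfonyl-bearing carbon (C11) to C9 of the enone (Michael addition), the C8 enolate closes onto the donor ester (Dieckmann, 6-exo-trig), and base-induced loss of benzenesulfinate across C9–C11 followed by enolisation gives the arene, so that no stereocentre is created and C5 and C10 cannot epimerise.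

Step 11
Reactants: 18 methyl 3-[(1S,2S)-5-hydroxy-7-(methoxymethoxy)-1-methyl-4-oxo-6-(propan-2-yl)-2-(prop-1-en-2-yl)-1,2,3,4-tetrahydronaphthalen-1-yl]propanoate
Product: 19 methyl 3-[(1S,2S)-7-(methoxymethoxy)-1-methyl-4,5,8-trioxo-6-(propan-2-yl)-2-(prop-1-en-2-yl)-1,2,3,4,5,8-hexahydronaphthalen-1-yl]propanoate
Conditions: (KSO3)2NO (3 equiv), KH2PO4 (aq.), acetone, 0 → 25 °C
Reagents that add atoms: potassium nitrosodisulfonate, [K+].[K+].[O]N(S(=O)(=O)[O-])S(=O)(=O)[O-]
Why: Teuber oxidation, in which the nitrosodisulfonate radical abstracts the phenolic hydrogen and a second equivalent couples at the free para position C11, activated by the neighbouring acetal oxygen, to give the 11,14-para-quinone.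

Step 12
Reactants: 19 methyl 3-[(1S,2S)-7-(methoxymethoxy)-1-methyl-4,5,8-trioxo-6-(propan-2-yl)-2-(prop-1-en-2-yl)-1,2,3,4,5,8-hexahydronaphthalen-1-yl]propanoate
Product: 20 methyl 3-[(1S,2S)-7-hydroxy-1-methyl-4,5,8-trioxo-6-(propan-2-yl)-2-(prop-1-en-2-yl)-1,2,3,4,5,8-hexahydronaphthalen-1-yl]propanoate (CNP0308749.1)
Conditions: 1 M HCl (aq.), THF, 0 → 25 °C
Reagents that add atoms: none
Why: Acid-catalysed hydrolysis of a methoxymethyl ether that is here a vinylogous acetal ester of the acidic hydroxyquinone and should therefore cleave under conditions that spare the methyl ester and the isopropenyl group.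

Compound list
1 | methyl vinyl ketone (but-3-en-2-one) | C=CC(C)=O | starting material
2 | 2-(triisopropylsilyloxy)buta-1,3-diene | C=CC(=C)O[Si](C(C)C)(C(C)C)C(C)C | intermediate
3 | methacrolein (2-methylprop-2-enal) | C=C(C)C=O | starting material
4 | 2-(triphenylphosphoranylidene)propanal | CC(C=O)=P(c1ccccc1)(c1ccccc1)c1ccccc1 | starting material
5 | (E)-2,4-dimethylpenta-2,4-dienal | O=C/C(C)=C/C(C)=C | intermediate
6 | (1R,6S)-1-methyl-6-(prop-1-en-2-yl)-4-(triisopropylsilyloxy)cyclohex-3-ene-1-carbaldehyde (formyl trans to isopropenyl) | C=C(C)[C@@H]1CC(O[Si](C(C)C)(C(C)C)C(C)C)=CC[C@@]1(C)C=O | intermediate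
7 | trimethyl phosphonoacetate | COC(=O)CP(=O)(OC)OC | starting material
8 | methyl (E)-3-[(1S,6S)-1-methyl-6-(prop-1-en-2-yl)-4-(triisopropylsilyloxy)cyclohex-3-en-1-yl]prop-2-enoate | C=C(C)[C@@H]1CC(O[Si](C(C)C)(C(C)C)C(C)C)=CC[C@@]1(C)/C=C/C(=O)OC | intermediate
9 | methyl 3-[(1R,6S)-1-methyl-6-(prop-1-en-2-yl)-4-(triisopropylsilyloxy)cyclohex-3-en-1-yl]propanoate | C=C(C)[C@@H]1CC(O[Si](C(C)C)(C(C)C)C(C)C)=CC[C@@]1(C)CCC(=O)OC | intermediate
10 | methyl 3-[(1R,6S)-1-methyl-4-oxo-6-(prop-1-en-2-yl)cyclohex-2-en-1-yl]propanoate | C=C(C)[C@@H]1CC(=O)C=C[C@@]1(C)CCC(=O)OC | intermediate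
11 | methyl 2-acetyl-3-methylbutanoate (methyl 2-isopropylacetoacetate, racemic) | CC(=O)C(C(C)C)C(=O)OC | starting material
12 | methyl 2-bromo-3-oxo-2-(propan-2-yl)butanoate (racemic, not isolated) | CC(=O)C(Br)(C(C)C)C(=O)OC | intermediate
13 | methyl 4-bromo-3-oxo-2-(propan-2-yl)butanoate (racemic) | BrCC(=O)C(C(C)C)C(=O)OC | intermediate
14 | methyl 3-oxo-4-(phenylsulfonyl)-2-(propan-2-yl)butanoate (racemic) | O=C(CS(=O)(=O)c1ccccc1)C(C(C)C)C(=O)OC | intermediate
15 | methyl 3-(methoxymethoxy)-4-(phenylsulfonyl)-2-(propan-2-yl)but-3-enoate (racemic, E/Z mixture, geometry not defined) | COCOC(=CS(=O)(=O)c1ccccc1)C(C(C)C)C(=O)OC | intermediate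
16 | Michael adduct: ketone of ring B carrying at C9 the chain CH(SO2Ph)–C(OCH2OMe)=C(iPr)–CO2Me (C5 and C10 as in 10; new centres as a mixture; not isolated) | C=C(C)[C@@H]1CC(=O)CC(C(C(OCOC)=C(C(C)C)C(=O)OC)S(=O)(=O)c2ccccc2)[C@@]1(C)CCC(=O)OC | intermediate
17 | cyclised sulfonyl diketone: ring C closed between C8 and C14, with 11-phenylsulfonyl, 12-methoxymethoxy, 13-isopropyl and 7,14-dioxo groups (C5 and C10 as in 10; C8, C9, C11 as a mixture; not isolated) | C=C(C)[C@@H]1CC(=O)C2C(C(C(OCOC)=C(C(C)C)C2=O)S(=O)(=O)c3ccccc3)[C@@]1(C)CCC(=O)OC | intermediate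
18 | methyl 3-[(1S,2S)-5-hydroxy-7-(methoxymethoxy)-1-methyl-4-oxo-6-(propan-2-yl)-2-(prop-1-en-2-yl)-1,2,3,4-tetrahydronaphthalen-1-yl]propanoate | C=C(C)[C@@H]1CC(=O)c2c(O)c(C(C)C)c(OCOC)cc2[C@@]1(C)CCC(=O)OC | intermediate
19 | methyl 3-[(1S,2S)-7-(methoxymethoxy)-1-methyl-4,5,8-trioxo-6-(propan-2-yl)-2-(prop-1-en-2-yl)-1,2,3,4,5,8-hexahydronaphthalen-1-yl]propanoate | C=C(C)[C@@H]1CC(=O)C2=C(C(=O)C(OCOC)=C(C(C)C)C2=O)[C@@]1(C)CCC(=O)OC | intermediate
20 | methyl 3-[(1S,2S)-7-hydroxy-1-methyl-4,5,8-trioxo-6-(propan-2-yl)-2-(prop-1-en-2-yl)-1,2,3,4,5,8-hexahydronaphthalen-1-yl]propanoate | C=C(C)[C@@H]1CC(=O)C2=C(C(=O)C(O)=C(C(C)C)C2=O)[C@@]1(C)CCC(=O)OC | target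

Total step count: 12. Longest linear sequence: 8 steps (steps 2, 3, 4, 5, 6, 10, 11, 12).

Steps most likely to fail

Step 3. The activated formyl group may be attacked by the silyl dienol ether in a Mukaiyama-type addition, the distal alkene may react or oligomerise, or the extended dienal may give poor enantioface discrimination. The fallback sets out from 2 and 5 and drops asymmetric catalysis: heating the two components alone (toluene, BHT, 120–130 °C, sealed tube) should give the racemic trans adduct, that is 6 together with its mirror image (1S,6R)-1-methyl-6-(prop-1-en-2-yl)-4-(triisopropylsilyloxy)cyclohex-3-ene-1-carbaldehyde F1. The relative configuration is still fixed by the (E)-dienal and no Lewis acid is present to divert the silyl enol ether. The enantiomers would be separated by preparative supercritical-fluid chromatography on a cellulose tris(3,5-dimethylphenylcarbamate) phase, and the route is rejoined at 6.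

Step 10. Conjugate addition of the stabilised sulfonyl anion at C9, next to the quaternary C10, may be slow or reversible, the enolate may close onto the propanoate ester, or loss of sulfinate may stall. The closure onto the propanoate ester would give a bridged diketone that cannot enolise and should revert by retro-Claisen cleavage, whereas the fused closure is made irreversible by aromatisation. The fallback sets out from 10 and 11 and closes ring C without sulfur. Ketoester 11 would be O-alkylated (NaH, MeOCH2Cl, THF) to methyl 3-(methoxymethoxy)-2-(propan-2-yl)but-2-enoate F2. Its γ-lithio dienolate (LiN(iPr)2, THF, −78 °C), more nucleophilic than the sulfonyl anion, should add to C9 of 10 and close in a Staunton–Weinreb-type Michael–Claisen sequence to the octahydronaphthalene-4,5-dione F3. Dehydrogenation with DDQ (dioxane, 25–60 °C) should then give the arene, and the route is rejoined at 18.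

Step 11. Hydrogen abstraction from the C14 phenol, which is chelated to the C7 ketone, may be slow, and forcing the oxidation may degrade the electron-rich ring. The fallback sets out from 18 and reverses the order of the last two operations. The aryl acetal would be cleaved under mild, alkene-tolerant conditions (ZnBr2, n-PrSH, CH2Cl2, 0 °C) to the resorcinol methyl 3-[(1S,2S)-5,7-dihydroxy-1-methyl-4-oxo-6-(propan-2-yl)-2-(prop-1-en-2-yl)-1,2,3,4-tetrahydronaphthalen-1-yl]propanoate F4. Its free, non-chelated C12 hydroxyl should allow aerobic oxidation at C11 (Co(salen), that is [N,N′-ethylenebis(salicylideneiminato)]cobalt, O2, MeCN, 25 °C), and the first-formed hydroxylated quinone tautomerises to the hydroxy-para-quinone, so the route is rejoined at 20.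

Further compounds
F1 | step 3 | (1S,6R)-1-methyl-6-(prop-1-en-2-yl)-4-(triisopropylsilyloxy)cyclohex-3-ene-1-carbaldehyde (mirror image of 6) | C=C(C)[C@H]1CC(O[Si](C(C)C)(C(C)C)C(C)C)=CC[C@]1(C)C=O
F2 | step 10 | methyl 3-(methoxymethoxy)-2-(propan-2-yl)but-2-enoate (E/Z mixture) | COCOC(C)=C(C(C)C)C(=O)OC
F3 | step 10 | methyl 3-[7-(methoxymethoxy)-1-methyl-4,5-dioxo-6-(propan-2-yl)-2-(prop-1-en-2-yl)-1,2,3,4,4a,5,8,8a-octahydronaphthalen-1-yl]propanoate (C5 and C10 of the abietane numbering as in 10; ring-fusion centres as a mixture) | C=C(C)[C@@H]1CC(=O)C2C(CC(OCOC)=C(C(C)C)C2=O)[C@@]1(C)CCC(=O)OC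
F4 | step 11 | methyl 3-[(1S,2S)-5,7-dihydroxy-1-methyl-4-oxo-6-(propan-2-yl)-2-(prop-1-en-2-yl)-1,2,3,4-tetrahydronaphthalen-1-yl]propanoate | C=C(C)[C@@H]1CC(=O)c2c(O)c(C(C)C)c(O)cc2[C@@]1(C)CCC(=O)OC
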